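**Retrosynthetic overview**

1. Target (1S)-lactol 18 ⇐ benzyl carbonate 16 by neutral hydrogenolysis; the C1–O bond is never broken.
2. 16 ⇐ racemic depsidone lactol 14 by an isothiourea-catalysed dynamic kinetic O-benzyloxycarbonylation, which sets the only stereocentre.
3. 14 ⇐ seco-acid 13 by closing the seven-membered depsidone lactone; 13 ⇐ diaryl ether 11 by global debenzylation, during which the hydroxyphthalide ring closes by itself.
4. 11 ⇐ SNAr of B-ring phenol 10 on A-ring aryl fluoride 5.
5. 5 from 3-fluoro-5-methylanisole (1); 10 from 5-bromo-2,4-dihydroxybenzoic acid (6). Ring order: γ-lactol (phthalide) ring, then depsidone ring.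

Assumption: the free lactol (hemiacylal) carbon can epimerise by ring–chain tautomerism when acid or base is present, so it is fixed on a configurationally stable carbonate, released last under neutral conditions, and the product is handled cold, neutral and aprotic.

**Route**

Step 1
Reactants: 1 3-fluoro-5-methylanisole
Product: 2 4-bromo-3-fluoro-5-methylanisole
Conditions: NBS (1.05 equiv), MeCN, 0 °C → rt
Reagents that add atoms: N-bromosuccinimide, O=C1CCC(=O)N1Br
Why: Electrophilic aromatic bromination goes para to the methoxy group, as with 3-fluoroanisole and 3,5-dimethylanisole.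

Step 2
Reactants: 2 4-bromo-3-fluoro-5-methylanisole
Product: 4 3-bromo-2-fluoro-6-methoxy-4-methylbenzaldehyde, via aryllithium 3 (not isolated)
Conditions: LDA (1.1 equiv), THF, −78 °C; DMF, −78 → 0 °C; 1 M HCl
Reagents that add atoms: N,N-dimethylformamide, CN(C)C=O; lithium diisopropylamide, [Li+].CC(C)[N-]C(C)C (supplies only the Li of 3)
Why: Directed ortho-metalation removes the one C–H flanked by F and OMe (no H is ortho to Br, so no halogen dance), and DMF formylates the aryllithium.

Step 3
Reactants: 4 3-bromo-2-fluoro-6-methoxy-4-methylbenzaldehyde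
Product: 5 benzyl 2-fluoro-3-formyl-4-methoxy-6-methylbenzoate
Conditions: Pd(OAc)2 (3 mol%), Xantphos (6 mol%), CO (1 atm), BnOH (2 equiv), Et3N (2 equiv), toluene, 80 °C
Reagents that add atoms: carbon monoxide, [C-]#[O+]; benzyl alcohol, OCc1ccccc1
Why: Pd-catalysed alkoxycarbonylation of the aryl bromide tolerates the aldehyde and the Ar–F bond, and the amine base does not generate benzyloxide for SNAr.

Step 4
Reactants: 6 5-bromo-2,4-dihydroxybenzoic acid
Product: 7 benzyl 2,4-bis(benzyloxy)-5-bromobenzoate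
Conditions: BnBr (3.3 equiv), K2CO3 (3.5 equiv), DMF, 60 °C
Reagents that add atoms: benzyl bromide, BrCc1ccccc1
Why: Williamson-type O-alkylation of the carboxylate and both phenoxides goes to completion in warm DMF.

Step 5
Reactants: 7 benzyl 2,4-bis(benzyloxy)-5-bromobenzoate
Product: 9 benzyl 2,4-bis(benzyloxy)-5-hydroxybenzoate, via arylboronate 8 (not isolated)
Conditions: Pd(dppf)Cl2 (3 mol%), B2pin2 (1.2 equiv), KOAc (3 equiv), dioxane, 90 °C; then 30% aq. H2O2, THF, 0 °C → rt
Reagents that add atoms: bis(pinacolato)diboron, CC1(C)OB(OC1(C)C)B1OC(C)(C)C(C)(C)O1 (boron unit of 8); hydrogen peroxide, OO (oxygen of 9)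
Why: Miyaura borylation followed by oxidation of the C–B bond turns the bromide into the phenol at the same carbon without touching the benzyl ester or ethers.

Step 6
Reactants: 9 benzyl 2,4-bis(benzyloxy)-5-hydroxybenzoate
Product: 10 benzyl 4,6-bis(benzyloxy)-2-formyl-3-hydroxybenzoate
Conditions: MgCl2 (2 equiv), Et3N (4 equiv), (CH2O)n (6 equiv), MeCN, reflux; 1 M HCl
Reagents that add atoms: paraformaldehyde (formaldehyde), C=O
Why: Magnesium-phenoxide-directed ortho-formylation (Casnati–Skattebøl) can only occur at the single free ortho position, between OH and the ester.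

Step 7
Reactants: 5 benzyl 2-fluoro-3-formyl-4-methoxy-6-methylbenzoate; 10 benzyl 4,6-bis(benzyloxy)-2-formyl-3-hydroxybenzoate
Product: 11 benzyl 4,6-bis(benzyloxy)-3-[2-(benzyloxycarbonyl)-6-formyl-5-methoxy-3-methylphenoxy]-2-formylbenzoate
Conditions: Cs2CO3 (1.5 equiv), DMSO, 60 °C
Reagents that add atoms: none
Why: SNAr succeeds because the fluoride is activated by an ortho-formyl and an ortho-ester group, and the only free OH of 10 is the nucleophile, so the ether forms at the correct oxygen.

Step 8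
Reactants: 11 benzyl 4,6-bis(benzyloxy)-3-[2-(benzyloxycarbonyl)-6-formyl-5-methoxy-3-methylphenoxy]-2-formylbenzoate
Product: 13 rac-3-formyl-4-methoxy-6-methyl-2-[(3,5,7-trihydroxy-1-oxo-1,3-dihydro-2-benzofuran-4-yl)oxy]benzoic acid, via open-chain formyl diacid 12 (not isolated)
Conditions: H2 (1 atm), 10% Pd/C, EtOAc–THF, rt, stopped at 4 equiv H2
Reagents that add atoms: none
Why: Hydrogenolysis removes both benzyl esters and both benzyl ethers, and the freed 2-formylbenzoic acid unit closes to the 3-hydroxyphthalide by ring–chain tautomerism, while the hindered A-ring aldehyde survives at 1 atm.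

Step 9
Reactants: 13 rac-3-formyl-4-methoxy-6-methyl-2-[(3,5,7-trihydroxy-1-oxo-1,3-dihydro-2-benzofuran-4-yl)oxy]benzoic acid
Product: 14 rac-1,4-dihydroxy-10-methoxy-8-methyl-3,7-dioxo-1,3-dihydro-7H-isobenzofuro[4,5-b][1,4]benzodioxepine-11-carbaldehyde
Conditions: DCC (1.1 equiv), THF (0.01 M), 0 °C → rt
Reagents that add atoms: none
Why: Carbodiimide lactonisation closes the seven-membered depsidone ring because only the 5-OH ortho to the diaryl ether can reach the activated acid, while the chelated 7-OH and the lactol OH cannot compete.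

Step 10
Reactants: 14 rac-1,4-dihydroxy-10-methoxy-8-methyl-3,7-dioxo-1,3-dihydro-7H-isobenzofuro[4,5-b][1,4]benzodioxepine-11-carbaldehyde
Product: 16 benzyl (1R)-11-formyl-4-hydroxy-10-methoxy-8-methyl-3,7-dioxo-1,3-dihydro-7H-isobenzofuro[4,5-b][1,4]benzodioxepin-1-yl carbonate, via open-chain tautomer 15 (not isolated)
Conditions: benzotetramisole (10 mol%, its enantiomer chosen for the (1R)-carbonate), dibenzyl dicarbonate (1.3 equiv), iPr2NEt (20 mol%), CHCl3, −20 °C
Reagents that add atoms: dibenzyl dicarbonate, O=C(OCc1ccccc1)OC(=O)OCc1ccccc1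
Why: Proposed new method: isothiourea-catalysed dynamic kinetic asymmetric O-benzyloxycarbonylation of a 3-hydroxyphthalide lactol with a dicarbonate; the catalyst attacks the dicarbonate to give an N-benzyloxycarbonyl isothiouronium ion (acyl C=O held syn to sulfur by the 1,5-S···O contact) whose benzyl carbonate counter-ion (→ BnOH + CO2) acts as base; the lactol enantiomers interconvert through open-chain tautomer 15 under amine catalysis faster than they are carbonylated, and only the enantiomer that can π-stack its benzo-lactone face on the cationic catalyst with the carbinol H turned toward the catalyst's phenyl group is acylated, so all of 14 is funnelled into one carbonate whose acylal centre no longer epimerises; the chelated 4-OH does not react at −20 °C; 16 is (1R) by CIP only because OCO2Bn outranks the ring oxygen, and it has the spatial arrangement of the (1S)-target; closest known reaction type: acylative dynamic kinetic resolution of lactols and 3-hydroxyphthalides with carboxylic anhydrides under chiral isothiourea or chiral DMAP catalysis, together with isothiourea-mediated carboxyl transfer from carbonates.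

Step 11
Reactants: 16 benzyl (1R)-11-formyl-4-hydroxy-10-methoxy-8-methyl-3,7-dioxo-1,3-dihydro-7H-isobenzofuro[4,5-b][1,4]benzodioxepin-1-yl carbonate
Product: 18 (1S)-1,4-dihydroxy-10-methoxy-8-methyl-3,7-dioxo-1,3-dihydro-7H-isobenzofuro[4,5-b][1,4]benzodioxepine-11-carbaldehyde (target), via hemicarbonate 17 (not isolated)
Conditions: H2 (1 atm), 5% Pd/C, EtOAc, 0 °C, 15–30 min; cold filtration, evaporation below 10 °C
Reagents that add atoms: none
Why: Hydrogenolysis cleaves only the PhCH2–O bond and the resulting carbonic acid monoester loses CO2 under neutral conditions, so the C1–O bond is never broken and the configuration is retained as (1S).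

**Compound list**

1 | 3-fluoro-5-methylanisole | COc1cc(C)cc(F)c1 | starting material
2 | 4-bromo-3-fluoro-5-methylanisole | COc1cc(C)c(Br)c(F)c1 | intermediate
3 | (3-bromo-2-fluoro-6-methoxy-4-methylphenyl)lithium | COc1cc(C)c(Br)c(F)c1[Li] | intermediate
4 | 3-bromo-2-fluoro-6-methoxy-4-methylbenzaldehyde | COc1cc(C)c(Br)c(F)c1C=O | intermediate
5 | benzyl 2-fluoro-3-formyl-4-methoxy-6-methylbenzoate | COc1cc(C)c(C(=O)OCc2ccccc2)c(F)c1C=O | intermediate
6 | 5-bromo-2,4-dihydroxybenzoic acid | OC(=O)c1cc(Br)c(O)cc1O | starting material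
7 | benzyl 2,4-bis(benzyloxy)-5-bromobenzoate | O=C(OCc1ccccc1)c1cc(Br)c(OCc2ccccc2)cc1OCc1ccccc1 | intermediate
8 | benzyl 2,4-bis(benzyloxy)-5-(4,4,5,5-tetramethyl-1,3,2-dioxaborolan-2-yl)benzoate | O=C(OCc1ccccc1)c1cc(B2OC(C)(C)C(C)(C)O2)c(OCc2ccccc2)cc1OCc1ccccc1 | intermediate
9 | benzyl 2,4-bis(benzyloxy)-5-hydroxybenzoate | O=C(OCc1ccccc1)c1cc(O)c(OCc2ccccc2)cc1OCc1ccccc1 | intermediate
10 | benzyl 4,6-bis(benzyloxy)-2-formyl-3-hydroxybenzoate | O=Cc1c(O)c(OCc2ccccc2)cc(OCc2ccccc2)c1C(=O)OCc1ccccc1 | intermediate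
11 | benzyl 4,6-bis(benzyloxy)-3-[2-(benzyloxycarbonyl)-6-formyl-5-methoxy-3-methylphenoxy]-2-formylbenzoate | COc1cc(C)c(C(=O)OCc2ccccc2)c(Oc2c(C=O)c(C(=O)OCc3ccccc3)c(OCc3ccccc3)cc2OCc2ccccc2)c1C=O | intermediate
12 | 3-(2-carboxy-6-formyl-5-methoxy-3-methylphenoxy)-2-formyl-4,6-dihydroxybenzoic acid | COc1cc(C)c(C(=O)O)c(Oc2c(O)cc(O)c(C(=O)O)c2C=O)c1C=O | intermediate
13 | rac-3-formyl-4-methoxy-6-methyl-2-[(3,5,7-trihydroxy-1-oxo-1,3-dihydro-2-benzofuran-4-yl)oxy]benzoic acid | COc1cc(C)c(C(=O)O)c(Oc2c(O)cc(O)c3C(=O)OC(O)c23)c1C=O | intermediate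
14 | rac-1,4-dihydroxy-10-methoxy-8-methyl-3,7-dioxo-1,3-dihydro-7H-isobenzofuro[4,5-b][1,4]benzodioxepine-11-carbaldehyde (racemic lactol) | COc1cc(C)c2c(c1C=O)Oc1c(cc(O)c3c1C(O)OC3=O)OC2=O | intermediate
15 | open-chain tautomer of 14 (depsidone with B-ring CHO next to the ether oxygen and CO2H next to the phenol, in place of the lactol) | COc1cc(C)c2c(c1C=O)Oc1c(cc(O)c(C(=O)O)c1C=O)OC2=O | intermediate
16 | benzyl (1R)-11-formyl-4-hydroxy-10-methoxy-8-methyl-3,7-dioxo-1,3-dihydro-7H-isobenzofuro[4,5-b][1,4]benzodioxepin-1-yl carbonate | COc1cc(C)c2c(c1C=O)Oc1c(cc(O)c3c1[C@@H](OC(=O)OCc4ccccc4)OC3=O)OC2=O | intermediate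
17 | (1R)-11-formyl-4-hydroxy-10-methoxy-8-methyl-3,7-dioxo-1,3-dihydro-7H-isobenzofuro[4,5-b][1,4]benzodioxepin-1-yl hydrogen carbonate | COc1cc(C)c2c(c1C=O)Oc1c(cc(O)c3c1[C@@H](OC(=O)O)OC3=O)OC2=O | intermediate
18 | (1S)-1,4-dihydroxy-10-methoxy-8-methyl-3,7-dioxo-1,3-dihydro-7H-isobenzofuro[4,5-b][1,4]benzodioxepine-11-carbaldehyde | COc1cc(C)c2c(c1C=O)Oc1c(cc(O)c3c1[C@@H](O)OC3=O)OC2=O | target

**Step count and risks**

Total steps: 11. Longest linear sequence: 8 (steps 1, 2, 3, 7, 8, 9, 10, 11; the B-ring branch, steps 4–6, is equally long).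

Most likely to fail:

Step 7 (SNAr giving a tetra-ortho-substituted diaryl ether). Both partners are hindered and the phenoxide of 10 is chelated. Fallback, setting out from 5 and 10 and returning at 13, makes the ether intramolecularly by a Smiles rearrangement of a depside. The fluoride of 5 is exchanged for OH (2-(methylsulfonyl)ethanol, NaH, DMF; SNAr then β-elimination) to give benzyl 3-formyl-2-hydroxy-4-methoxy-6-methylbenzoate F1. Hydrogenolysis (H2, Pd/C, EtOAc) gives 3-formyl-2-hydroxy-4-methoxy-6-methylbenzoic acid F2. This acid is esterified with the free OH of 10 (TFAA, toluene, rt) to give the depside benzyl 4,6-bis(benzyloxy)-2-formyl-3-[(3-formyl-2-hydroxy-4-methoxy-6-methylbenzoyl)oxy]benzoate F3. With K2CO3 in DMSO at rt the A-ring phenoxide attacks the B-ring ipso carbon (activated by the ortho-formyl group) through a six-membered spiro intermediate and expels the carboxylate. This gives 2-[4,6-bis(benzyloxy)-3-(benzyloxycarbonyl)-2-formylphenoxy]-3-formyl-4-methoxy-6-methylbenzoic acid F4, which is hydrogenolysed as in step 8 to 13.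

Step 10 (the proposed new dynamic kinetic carbonylation). Risks are low selectivity and capture of the open-chain carboxylate as a benzyl ester. The sense of induction is to be established on the first run; the configuration of 16 must be checked (X-ray or CD). Fallback with known chemistry, setting out from 14 and returning at 16: benzyl chloroformate and pyridine in CH2Cl2 at 0 °C give the racemic benzyl carbonate F5. Preparative SFC on a chiral stationary phase separates 16 from its enantiomer, the (1S)-benzyl carbonate F6. F6 is hydrogenolysed under the step 11 conditions back to the lactol and recycled.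

Step 11 (release of the lactol). Risks are reduction of the aryl aldehyde, hydrogenolysis of the benzylic C1–O bond, and epimerisation of the product on work-up. Fallback, setting out from 14 and returning at 18, replaces hydrogenolysis by photolysis. Step 10 is run with 4,5-dimethoxy-2-nitrobenzyl chloroformate (1.2 equiv) and iPr2NEt (1.2 equiv) in place of dibenzyl dicarbonate to give the (1R)-4,5-dimethoxy-2-nitrobenzyl carbonate F7. Irradiation at 365 nm in MeCN at 0 °C releases 18 under neutral, metal-free conditions without touching the C1–O bond.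

**Further compounds**

F1 | step 7 | benzyl 3-formyl-2-hydroxy-4-methoxy-6-methylbenzoate | COc1cc(C)c(C(=O)OCc2ccccc2)c(O)c1C=O
F2 | step 7 | 3-formyl-2-hydroxy-4-methoxy-6-methylbenzoic acid | COc1cc(C)c(C(=O)O)c(O)c1C=O
F3 | step 7 | benzyl 4,6-bis(benzyloxy)-2-formyl-3-[(3-formyl-2-hydroxy-4-methoxy-6-methylbenzoyl)oxy]benzoate | COc1cc(C)c(C(=O)Oc2c(C=O)c(C(=O)OCc3ccccc3)c(OCc3ccccc3)cc2OCc2ccccc2)c(O)c1C=O
F4 | step 7 | 2-[4,6-bis(benzyloxy)-3-(benzyloxycarbonyl)-2-formylphenoxy]-3-formyl-4-methoxy-6-methylbenzoic acid | COc1cc(C)c(C(=O)O)c(Oc2c(C=O)c(C(=O)OCc3ccccc3)c(OCc3ccccc3)cc2OCc2ccccc2)c1C=O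
F5 | step 10 | rac-benzyl 11-formyl-4-hydroxy-10-methoxy-8-methyl-3,7-dioxo-1,3-dihydro-7H-isobenzofuro[4,5-b][1,4]benzodioxepin-1-yl carbonate | COc1cc(C)c2c(c1C=O)Oc1c(cc(O)c3c1C(OC(=O)OCc4ccccc4)OC3=O)OC2=O
F6 | step 10 | benzyl (1S)-11-formyl-4-hydroxy-10-methoxy-8-methyl-3,7-dioxo-1,3-dihydro-7H-isobenzofuro[4,5-b][1,4]benzodioxepin-1-yl carbonate | COc1cc(C)c2c(c1C=O)Oc1c(cc(O)c3c1[C@H](OC(=O)OCc4ccccc4)OC3=O)OC2=O
F7 | step 11 | 4,5-dimethoxy-2-nitrobenzyl (1R)-11-formyl-4-hydroxy-10-methoxy-8-methyl-3,7-dioxo-1,3-dihydro-7H-isobenzofuro[4,5-b][1,4]benzodioxepin-1-yl carbonate | COc1cc(C)c2c(c1C=O)Oc1c(cc(O)c3c1[C@@H](OC(=O)OCc4cc(OC)c(OC)cc4[N+](=O)[O-])OC3=O)OC2=O
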